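(The numbers in the tables come from a simulation for an exercise; noise was put on by code.)

Target above 0.950 equiv is impossible on this recipe: each target costs one partner, the limiting reagent, and each over-reaction product costs two. Once the partner charge has fully reacted, target as a fraction of the charge equals twice the coupled fraction minus the partner equivalents. The south-west run, taken as having used up its partner, reads from a last target reading of 38.5 % as 66.8 % of coupled fraction, the share of substrate charged that became target or over-reaction product. With the partner charge held and fully reacted, each point of coupled fraction gained is worth two points of target.

| flask | substrate | partner | rival reagent | remark | time |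
|---|---|---|---|---|---|
| south-west | 0.010 M | 0.95 equiv | 1.2 equiv | run made earlier |  |
| north | 0.010 M | 0.95 equiv | 1.8 equiv | run made earlier |  |
| alpha | 0.010 M | 0.950 equiv | 1.20 equiv | everything together at the start | 15 h |
| delta | 0.010 M (fed, over 6.0 h) | 0.950 equiv | 1.20 equiv | all else is in the flask from the start; the feed brings no volume worth counting | 15 h |
| gamma | 0.010 M | 0.950 equiv | 1.20 equiv (fed, over 6.0 h) | all else is in the flask from the start; the feed brings no volume worth counting | 15 h |

- south-west (time / h: target / %, substrate / %): 1.33: 47.7, 4.6; 3.00: 43.0, 1.5; 6.00: 39.7, 1.2; 15.0: 38.5, 0.4
- north (time / h: target / %, substrate / %): 1.00: 42.5, 3.5; 2.50: 35.2, 0.7; 3.00: 33.1, 0.8; 5.00: 28.6, 0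

(each reading ± 0.3 percentage points)

- for target the crystals are counted in
- as a solid, counted per litre of solution: crystals
- steps that have been proposed: substrate + partner -> target; substrate + rival reagent -> side product; crystals <-> target; rival reagent -> decomposed reagent; partner + target -> over-reaction product

- the flask with the highest amount of target, in percent of the substrate charged ("all alike" if they lie within 1.5 percentage points) (alpha / delta / gamma / all alike)
- final target, as a percentage of the substrate charged, in alpha
- final target, as a percentage of the substrate charged, in delta
- final target, as a percentage of the substrate charged, in gamma

Gamma can be bracketed by two extreme flasks. With the rival reagent all in at the start it becomes alpha, a repeat of south-west, with coupled fraction 66.8 % and target near 38.5 %. With neither side product nor over-reaction product, the coupled fraction and the target both equal the partner charge, 95.0 %. The real gamma must lie between them. South-west had substrate down to 4.6 % at 1.33 h, sooner than the 6.0 h feed, and by then gamma has received 22.2 % of its rival reagent, which lifts it off the lower end. South-west's target readings, though, fell from 47.7 % to 38.5 %, a fall read as over-reaction; gamma holds the same partner and target, so it is expected below the upper end.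

The forecast chose gamma, with 38.3 % in alpha, 32 % in delta and 55 % in gamma, reasoning that “Gamma keeps rival low during the fast coupling”.

The flasks give 38.5 % in alpha, 32.6 % in delta and 62.7 % in gamma, so gamma stands highest.

    substrate + partner → target (k = 8.00 M⁻¹ min⁻¹)
    substrate + rival reagent → side product (k = 2.17 M⁻¹ min⁻¹)
    crystals ⇌ target, rate k3*(cs3 - [target]) while solid is left; crystals form when [target] > cs3 (solubility = 8.80 mM, k = 0.130 min⁻¹)
    rival reagent → decomposed reagent (k = 0.00924 min⁻¹)
    partner + target → over-reaction product (k = 1.76 M⁻¹ min⁻¹)

Gamma ends with 0 % of its partner and a coupled fraction of 78.8 %, 12 percentage points above the 66.8 % read from south-west, and twice its fraction minus the partner equivalents is its 62.7 % of target. The step from partner + target to over-reaction product has the largest single effect on the contrast with delta: a run without that step shrinks the gap between gamma and delta from 30 points to 0.44 points. The neighbour of delta charged with 0.570 equiv of partner ends with 0 % of it and a coupled fraction of 42.8 %, and twice that fraction minus its partner equivalents is the 28.7 % of target it holds.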